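**Retrosynthetic overview**
1. C1′ stereocentre (R): lipase kinetic resolution of the racemic 1′-alcohol, which delivers the (R)-acetate directly.
2. 5E bromomethylene (Br syn to C4–Br): photochemical Z→E isomerisation of the thermodynamic 5Z alcohol, then separation.
3. C1′–O bond: Wohl–Ziegler bromination of the 3-butyl chain, then solvolysis.
4. The only ring (butenolide): oxidative cyclodehydration of 3,5-dibromo-2-butyllevulinic acid in H2SO4, which installs C4–Br and =CHBr together.
5. 2-Butyllevulinic acid: from ethyl acetoacetate and ethyl 2-bromohexanoate.

Assumption: I read the SMILES literally, i.e. C1′ is R and the exocyclic Br is cis to C4 and anti to the ring O (5E by CIP); omitting step 7 would give the 5Z isomer instead.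

**Step 1**
Reactants: 1 ethyl acetoacetate; 2 ethyl 2-bromohexanoate (racemic)
Product: 3 diethyl 2-acetyl-3-butylbutanedioate (diastereomer mixture)
Conditions: NaOEt, EtOH, reflux
Reagents that add atoms: none (both partners are numbered reactants)
Why: Acetoacetic ester alkylation (SN2 of the enolate on the α-bromo ester) assembles the full C9 skeleton; the stereocentres formed here are destroyed later.

**Step 2**
Reactants: 3
Product: 4 2-butyl-4-oxopentanoic acid (2-butyllevulinic acid)
Conditions: 6 M HCl, reflux
Reagents that add atoms: water, O
Why: Ester hydrolysis, then decarboxylation of the β-keto acid only; the carboxyl next to the butyl group is γ to the ketone and is retained.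

**Step 3**
Reactants: 4
Product: 5 3,5-dibromo-2-butyl-4-oxopentanoic acid (diastereomer mixture, used crude)
Conditions: Br2 (2 equiv), cat. HBr, CHCl3, 20–40 °C
Reagents that add atoms: bromine, BrBr
Why: Acid-catalysed ketone α-bromination via the enols, first at the more substituted C3 and then at the methyl carbon C5.

**Step 4**
Reactants: 5
Product: 6 (5Z)-4-bromo-5-(bromomethylidene)-3-butylfuran-2(5H)-one
Conditions: conc. H2SO4, 100–110 °C, 20 min; pour onto ice
Reagents that add atoms: none
Why: Enol-lactonisation and dehydration with in-situ oxidation by H2SO4 (net loss of H2O and 2 H) gives the conjugated butenolide as the thermodynamic 5Z isomer (Br syn to the ring O).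

**Step 5**
Reactants: 6
Product: 7 (5Z)-4-bromo-3-(1-bromobutyl)-5-(bromomethylidene)furan-2(5H)-one (racemic)
Conditions: NBS (1.1 equiv), cat. (BzO)2, CCl4 or PhCF3, reflux, hν
Reagents that add atoms: N-bromosuccinimide, O=C1CCC(=O)N1Br
Why: Wohl–Ziegler radical bromination attacks the only allylic C–H position, C1′ next to C3=C4; the vinyl bromides and lactone are inert, and no stereocontrol is needed.

**Step 6**
Reactants: 7
Product: 8 (5Z)-4-bromo-5-(bromomethylidene)-3-(1-hydroxybutyl)furan-2(5H)-one (racemic)
Conditions: H2O/DMSO (1:4), 60 °C
Reagents that add atoms: water, O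
Why: SN1-type solvolysis of the secondary allylic bromide through a halogen-stabilised allylic cation; the enol lactone survives neutral to weakly acidic water.

**Step 7**
Reactants: 8
Product: 9 (5E)-4-bromo-5-(bromomethylidene)-3-(1-hydroxybutyl)furan-2(5H)-one (racemic)
Conditions: hν (350 nm, Pyrex), degassed dilute MeCN, 20 °C, to the photostationary state; separate E from Z on silica/HPLC and recycle Z-8; handle 9 in the dark
Reagents that add atoms: none
Why: Photochemical E/Z isomerisation about the exocyclic C5=C bond gives a Z/E mixture from which the more hindered 5E isomer is isolated; no bonds are made or broken.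

**Step 8**
Reactants: 9 (racemic)
Product: 10 acetoxyfimbrolide, (1R)-1-[(5E)-4-bromo-5-(bromomethylidene)-2-oxo-2,5-dihydrofuran-3-yl]butyl acetate
Conditions: Burkholderia cepacia lipase (Amano PS-IM) or CAL-B, vinyl acetate (5 equiv), MTBE, 35 °C, dark, stop at ≤45% conversion; chromatograph 10 from the unreacted (S)-enantiomer of 9
Reagents that add atoms: vinyl acetate, C=COC(C)=O
Why: Lipase-catalysed acylative kinetic resolution; by the Kazlauskas rule (large group furanonyl, medium group propyl) only the (R)-enantiomer of 9 is acylated, so the R stereocentre is set here in the last step and cannot be scrambled afterwards.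

Optional, not counted: the recovered (S)-enantiomer of 9 can be converted to more 10 by Mitsunobu inversion (AcOH, PPh3, DIAD).

**Compound list**
1 | ethyl acetoacetate | CCOC(=O)CC(C)=O | starting material
2 | ethyl 2-bromohexanoate (racemic) | CCCCC(Br)C(=O)OCC | starting material
3 | diethyl 2-acetyl-3-butylbutanedioate | CCCCC(C(=O)OCC)C(C(C)=O)C(=O)OCC | intermediate
4 | 2-butyl-4-oxopentanoic acid | CCCCC(CC(C)=O)C(O)=O | intermediate
5 | 3,5-dibromo-2-butyl-4-oxopentanoic acid | CCCCC(C(O)=O)C(Br)C(=O)CBr | intermediate
6 | (5Z)-4-bromo-5-(bromomethylidene)-3-butylfuran-2(5H)-one | CCCCC1=C(Br)/C(=C/Br)OC1=O | intermediate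
7 | (5Z)-4-bromo-3-(1-bromobutyl)-5-(bromomethylidene)furan-2(5H)-one, racemic | CCCC(Br)C1=C(Br)/C(=C/Br)OC1=O | intermediate
8 | (5Z)-4-bromo-5-(bromomethylidene)-3-(1-hydroxybutyl)furan-2(5H)-one, racemic | CCCC(O)C1=C(Br)/C(=C/Br)OC1=O | intermediate
9 | (5E)-4-bromo-5-(bromomethylidene)-3-(1-hydroxybutyl)furan-2(5H)-one, racemic | CCCC(O)C1=C(Br)/C(=C\Br)OC1=O | intermediate
10 | acetoxyfimbrolide, (1R,5E) | CCC[C@@H](OC(C)=O)C1=C(Br)/C(=C\Br)OC1=O | target

**Totals**
Total steps: 8. Longest linear sequence: 8.

**Three steps most likely to fail, with fallbacks**
1. Step 7 (Z→E photoisomerisation): the photostationary ratio may be poor, or C–Br photolysis may compete. Fallback: set 5E stereospecifically by anti-bromolactonisation (NBS, KHCO3) of a 2-(1-acyloxybutyl)-3-bromopent-2-en-4-ynoic acid with CO2H cis to the ethynyl group, where O and Br add trans across the terminal alkyne (5-exo-dig). That acid could come from selective mono-Sonogashira alkynylation of the corresponding 3,3-dihaloacrylate.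
2. Step 4 (H2SO4 oxidative cyclisation): modest yield and product mixtures are likely. Fallback: build the ring non-oxidatively by CuBr2 bromolactonisation of 2-butylpenta-2,3-dienoic acid to 4-bromo-3-butyl-5-methylfuran-2(5H)-one. Then brominate and eliminate at C5 to the 5-methylene compound, and use Br2 addition/base elimination to reach the bromomethylene.
3. Step 8 (lipase resolution): the hindered carbinol with a propyl "medium" group may react slowly or with low selectivity, and the halo-enol lactone could inactivate the enzyme. Fallback: replace resolution with asymmetric reduction, i.e. oxidise the racemic alcohol to the 3-butanoyl ketone (Dess–Martin), reduce with (S)-CBS/catecholborane to the (R)-alcohol, then acetylate with Ac2O/pyridine.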